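Ring D, the 2,2-dimethylpyran fused to ring B, is cut back to acetone. Its oxygen sits on C-2', ortho to C-3', the carbon that carries the C-4''/C-3'' chain. A ketone at C-4'' therefore acidifies C-3'' and activates a fluoride on C-2'. In one operation the lithium enolate of a (3R)-3'-acetyl-2'-fluoro-4'-O-MOM isoflavan adds to acetone (C-3''–C-2'' bond) and the tertiary aldolate displaces fluoride (O–C-2' bond), which settles 2'-O against 4'-O closure. The isoflavan comes from an aromatic Claisen rearrangement, an asymmetric hydroboration that sets C-3 and a Mitsunobu closure. Reduction, dehydration and MOM removal complete the target.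

Key step: step 10

Assumption: the single stereocentre of the target (C-3) is R. In step 7 the ligand antipode is chosen (both derive from commercial tert-leucinol) so that hydrogen reaches the alkene face that gives R. Locants follow isoflavan numbering, with primes for ring B and double primes for ring D.

Step 1
Reactants: 1 1,3-dimethoxybenzene; 2 prenyl bromide (1-bromo-3-methylbut-2-ene)
Product: 4 1,3-dimethoxy-2-(3-methylbut-2-en-1-yl)benzene, via 2,6-dimethoxyphenyllithium 3 (not isolated)
Conditions: n-BuLi, THF, 0 → 23 °C; then 2, 0 °C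
Reagents that add atoms: n-butyllithium, CCCC[Li] (lithium of 3 only)
Why: Directed ortho-metalation places lithium on the carbon shared by both methoxy groups, and the aryllithium displaces the primary allylic bromide in SN2 fashion.

Step 2
Reactants: 4 1,3-dimethoxy-2-(3-methylbut-2-en-1-yl)benzene
Product: 6 3,5-dimethoxy-4-(3-methylbut-2-en-1-yl)phenol, via aryl pinacol boronate 5 (not isolated)
Conditions: [Ir(OMe)(cod)]2 (1.5 mol %), 4,4'-di-tert-butyl-2,2'-bipyridine (3 mol %), B2pin2, THF, 70 °C; then aq NaOH, H2O2, 0 °C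
Reagents that add atoms: bis(pinacolato)diboron, CC1(C)OB(OC1(C)C)B1OC(C)(C)C(C)(C)O1 (boryl group of 5 only); hydrogen peroxide, OO (phenol oxygen)
Why: Sterically governed iridium-catalysed aromatic C–H borylation should reach only the C–H flanked by two hydrogens (para to the prenyl group), and alkaline peroxide oxidation of the boronate gives the phenol without touching the unactivated trisubstituted alkene.

Step 3
Reactants: 7 4-bromo-3-fluorophenol
Product: 8 1-bromo-2-fluoro-4-(methoxymethoxy)benzene
Conditions: MOMCl, i-Pr2NEt, CH2Cl2, 0 → 23 °C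
Reagents that add atoms: chloromethyl methyl ether, COCCl
Why: Simple O-alkylation of the phenol installs an acetal that survives all basic steps and later serves as an ortho-directing group.

Step 4
Reactants: 8 1-bromo-2-fluoro-4-(methoxymethoxy)benzene; 9 2-bromoprop-2-en-1-ol
Product: 11 2-[2-fluoro-4-(methoxymethoxy)phenyl]prop-2-en-1-ol, via aryl pinacol boronate 10 (not isolated)
Conditions: B2pin2, Pd(dppf)Cl2 (3 mol %), KOAc, 1,4-dioxane, 90 °C; then 9, aq K2CO3, 80 °C
Reagents that add atoms: bis(pinacolato)diboron, CC1(C)OB(OC1(C)C)B1OC(C)(C)C(C)(C)O1 (boryl group of 10 only)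
Why: A one-pot Miyaura borylation and Suzuki–Miyaura coupling joins the aryl carbon to the vinylic bromide carbon and avoids an ortho-fluoroaryl lithium or magnesium species.

Step 5
Reactants: 6 3,5-dimethoxy-4-(3-methylbut-2-en-1-yl)phenol; 11 2-[2-fluoro-4-(methoxymethoxy)phenyl]prop-2-en-1-ol
Product: 12 5-({2-[2-fluoro-4-(methoxymethoxy)phenyl]prop-2-en-1-yl}oxy)-1,3-dimethoxy-2-(3-methylbut-2-en-1-yl)benzene
Conditions: PPh3, DIAD, THF, 0 → 23 °C
Reagents that add atoms: none
Why: Mitsunobu etherification of an unhindered phenol with a primary allylic alcohol is reliable, and SN2 and SN2' attack on the 2-arylallyl unit give the same ether.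

Step 6
Reactants: 12 the aryl 2-arylallyl ether
Product: 14 2-{2-[2-fluoro-4-(methoxymethoxy)phenyl]prop-2-en-1-yl}-3,5-dimethoxy-4-(3-methylbut-2-en-1-yl)phenol, via ortho-dienone 13 (not isolated)
Conditions: PhNEt2, 190 °C (sealed tube)
Reagents that add atoms: none
Why: The aromatic Claisen rearrangement ([3,3]-sigmatropic shift, then enolisation) forms the C-4–C-4a bond; the two ortho positions are equivalent by symmetry, and the basic solvent suppresses acid-induced closure to a dihydrobenzofuran.

Step 7
Reactants: 14 the ortho-(2-arylallyl)phenol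
Product: 16 2-{(2R)-2-[2-fluoro-4-(methoxymethoxy)phenyl]-3-hydroxypropyl}-3,5-dimethoxy-4-(3-methylbut-2-en-1-yl)phenol, via O,C-bis(pinacolboryl) compound 15 (not isolated)
Conditions: L*·CoCl2 (2 mol %; L* = single enantiomer of 4-tert-butyl-2-{6-[1-(2,6-diisopropylphenylimino)ethyl]pyridin-2-yl}-4,5-dihydrooxazole), NaBHEt3 (6 mol %), HBpin (2.3 equiv), THF, 23 °C; then aq NaOH, H2O2, 0 °C
Reagents that add atoms: pinacolborane, CC1(C)OBOC1(C)C (boryl groups of 15 only); hydrogen peroxide, OO (hydroxyl oxygen of 16)
Why: Cobalt-catalysed enantioselective anti-Markovnikov hydroboration of a 1,1-disubstituted aryl alkene delivers hydrogen to the internal carbon from the face selected by the chiral ligand and so sets C-3 as R; the phenol is masked in the flask as its boryl ether, the trisubstituted prenyl alkene stays inert, and the oxidation does not touch the stereocentre.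

Step 8
Reactants: 16 the (R)-phenol alcohol
Product: 17 (3R)-3-[2-fluoro-4-(methoxymethoxy)phenyl]-5,7-dimethoxy-6-(3-methylbut-2-en-1-yl)chromane
Conditions: PPh3, DIAD, THF, 0 → 23 °C
Reagents that add atoms: none
Why: Intramolecular Mitsunobu etherification (6-exo-tet displacement at the primary carbon C-2) closes ring C without involving the neighbouring stereocentre.

Step 9
Reactants: 17 the (3R)-2'-fluoro-4'-O-MOM isoflavan
Product: 19 1-{3-[(3R)-5,7-dimethoxy-6-(3-methylbut-2-en-1-yl)chroman-3-yl]-2-fluoro-6-(methoxymethoxy)phenyl}ethan-1-one, via 3'-lithio isoflavan 18 (not isolated)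
Conditions: n-BuLi, THF, −78 °C; then MeC(O)N(OMe)Me, −78 → 0 °C; aq NH4Cl
Reagents that add atoms: n-butyllithium, CCCC[Li] (lithium of 18 only); N-methoxy-N-methylacetamide, CC(=O)N(C)OC
Why: Directed ortho-metalation should occur at −78 °C only at C-3', the position flanked by fluorine and the MOM ether (loss of LiF to an aryne is frozen out at this temperature), and the Weinreb ketone synthesis stops at the methyl ketone.

Step 10
Reactants: 19 the 3'-acetyl-2'-fluoro isoflavan; 20 acetone
Product: 23 8-[(3R)-5,7-dimethoxy-6-(3-methylbut-2-en-1-yl)chroman-3-yl]-5-(methoxymethoxy)-2,2-dimethylchroman-4-one, via lithium enolate 21 (not isolated), via lithium aldolate 22 (not isolated)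
Conditions: LiHMDS (1.1 equiv), THF, −78 °C; 20 (5 equiv), −78 °C; then warm to 40 °C
Reagents that add atoms: lithium hexamethyldisilazide, [Li]N([Si](C)(C)C)[Si](C)(C)C (lithium of 21 and 22 only)
Why: LiHMDS converts the only enolisable carbonyl group of 19 into enolate 21, which adds through C-3'' to acetone to give the chelated tertiary aldolate 22 (C-3''–C-2'' bond), and on warming the alkoxide attacks C-2' ortho to the ketone and the Meisenheimer adduct expels fluoride as LiF (O–C-2' bond). The closest known reaction types are the directed lithium aldol addition, the domino aldol–SNAr and Michael–SNAr annulations of 2-fluoroaryl carbonyl compounds, and stepwise aldol/SNAr routes to chroman-4-ones. Ring D closes by a six-membered addition–elimination at an sp2 carbon (6-exo-trig with respect to C-2'=C-1'), helped by the gem-dimethyl effect and by the chelate that holds ketone and alkoxide in one plane. No stereocentre is formed, and C-3 is safe because its hydrogen stands meta to the acyl group and is not acidified. The step needs cross-aldol chemoselectivity, which is secured by preforming 21 and adding acetone cold and in excess, so that the reversible aldolate stays populated while precipitation of LiF makes the closure irreversible. It also needs 2'-O regioselectivity, which is secured because only C-2' carries a leaving group while O-4' is locked as its MOM ether, placed meta to C-2' where it does not oppose the negative charge of the adduct.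

Step 11
Reactants: 23 the 5-O-MOM 2,2-dimethylchroman-4-one
Product: 26 kanzonol I, via chroman-4-ol 24 (not isolated), via MOM-protected chromene 25 (not isolated)
Conditions: NaBH4, THF–MeOH, 0 → 23 °C; then 3 M aq HCl, 40 °C, dilute
Reagents that add atoms: none
Why: Hydride reduction gives the benzylic alcohol (epimers at C-4'' are irrelevant); acidifying the same flask causes E1 dehydration through a cation stabilised by the two ortho oxygens and hydrolyses the MOM acetal, while C-3 and the prenyl group, which has no free ortho hydroxyl, are not involved.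

Compound list
1 | 1,3-dimethoxybenzene | COc1cccc(OC)c1 | starting material
2 | prenyl bromide (1-bromo-3-methylbut-2-ene) | CC(C)=CCBr | starting material
3 | 2,6-dimethoxyphenyllithium | COc1cccc(OC)c1[Li] | intermediate
4 | 1,3-dimethoxy-2-(3-methylbut-2-en-1-yl)benzene | COc1cccc(OC)c1CC=C(C)C | intermediate
5 | 2-[3,5-dimethoxy-4-(3-methylbut-2-en-1-yl)phenyl]-4,4,5,5-tetramethyl-1,3,2-dioxaborolane | COc1cc(B2OC(C)(C)C(C)(C)O2)cc(OC)c1CC=C(C)C | intermediate
6 | 3,5-dimethoxy-4-(3-methylbut-2-en-1-yl)phenol | COc1cc(O)cc(OC)c1CC=C(C)C | intermediate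
7 | 4-bromo-3-fluorophenol | Oc1ccc(Br)c(F)c1 | starting material
8 | 1-bromo-2-fluoro-4-(methoxymethoxy)benzene | COCOc1ccc(Br)c(F)c1 | intermediate
9 | 2-bromoprop-2-en-1-ol | OCC(Br)=C | starting material
10 | 2-[2-fluoro-4-(methoxymethoxy)phenyl]-4,4,5,5-tetramethyl-1,3,2-dioxaborolane | COCOc1ccc(B2OC(C)(C)C(C)(C)O2)c(F)c1 | intermediate
11 | 2-[2-fluoro-4-(methoxymethoxy)phenyl]prop-2-en-1-ol | COCOc1ccc(C(=C)CO)c(F)c1 | intermediate
12 | 5-({2-[2-fluoro-4-(methoxymethoxy)phenyl]prop-2-en-1-yl}oxy)-1,3-dimethoxy-2-(3-methylbut-2-en-1-yl)benzene | COc1cc(OCC(=C)c2ccc(OCOC)cc2F)cc(OC)c1CC=C(C)C | intermediate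
13 | 6-{2-[2-fluoro-4-(methoxymethoxy)phenyl]prop-2-en-1-yl}-3,5-dimethoxy-4-(3-methylbut-2-en-1-yl)cyclohexa-2,4-dien-1-one (racemic) | COC1=CC(=O)C(CC(=C)c2ccc(OCOC)cc2F)C(OC)=C1CC=C(C)C | intermediate
14 | 2-{2-[2-fluoro-4-(methoxymethoxy)phenyl]prop-2-en-1-yl}-3,5-dimethoxy-4-(3-methylbut-2-en-1-yl)phenol | COc1cc(O)c(CC(=C)c2ccc(OCOC)cc2F)c(OC)c1CC=C(C)C | intermediate
15 | (R)-configured primary alkyl pinacol boronate of 14 with the phenol oxygen carried as its pinacolboryl ether | COc1cc(OB2OC(C)(C)C(C)(C)O2)c(c(OC)c1CC=C(C)C)C[C@H](c1ccc(OCOC)cc1F)CB1OC(C)(C)C(C)(C)O1 | intermediate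
16 | 2-{(2R)-2-[2-fluoro-4-(methoxymethoxy)phenyl]-3-hydroxypropyl}-3,5-dimethoxy-4-(3-methylbut-2-en-1-yl)phenol | COc1cc(O)c(c(OC)c1CC=C(C)C)C[C@H](c1ccc(OCOC)cc1F)CO | intermediate
17 | (3R)-3-[2-fluoro-4-(methoxymethoxy)phenyl]-5,7-dimethoxy-6-(3-methylbut-2-en-1-yl)chromane | COc1cc2c(c(OC)c1CC=C(C)C)C[C@H](c1ccc(OCOC)cc1F)CO2 | intermediate
18 | 3'-lithio derivative of 17 (lithium between fluorine and the MOM ether) | COc1cc2c(c(OC)c1CC=C(C)C)C[C@H](c1ccc(OCOC)c([Li])c1F)CO2 | intermediate
19 | 1-{3-[(3R)-5,7-dimethoxy-6-(3-methylbut-2-en-1-yl)chroman-3-yl]-2-fluoro-6-(methoxymethoxy)phenyl}ethan-1-one | COc1cc2c(c(OC)c1CC=C(C)C)C[C@H](c1ccc(OCOC)c(C(C)=O)c1F)CO2 | intermediate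
20 | acetone | CC(C)=O | starting material
21 | lithium enolate of 19 | COc1cc2c(c(OC)c1CC=C(C)C)C[C@H](c1ccc(OCOC)c(C(=C)[O-])c1F)CO2.[Li+] | intermediate
22 | lithium aldolate (3-oxido-3-methylbutanoyl side chain on C-3') | COc1cc2c(c(OC)c1CC=C(C)C)C[C@H](c1ccc(OCOC)c(C(=O)CC(C)(C)[O-])c1F)CO2.[Li+] | intermediate
23 | 8-[(3R)-5,7-dimethoxy-6-(3-methylbut-2-en-1-yl)chroman-3-yl]-5-(methoxymethoxy)-2,2-dimethylchroman-4-one | COc1cc2c(c(OC)c1CC=C(C)C)C[C@H](c1ccc(OCOC)c3c1OC(C)(C)CC3=O)CO2 | intermediate
24 | 8-[(3R)-5,7-dimethoxy-6-(3-methylbut-2-en-1-yl)chroman-3-yl]-5-(methoxymethoxy)-2,2-dimethylchroman-4-ol (both epimers at the carbinol carbon) | COc1cc2c(c(OC)c1CC=C(C)C)C[C@H](c1ccc(OCOC)c3c1OC(C)(C)CC3O)CO2 | intermediate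
25 | (3R)-5,7-dimethoxy-3-[5-(methoxymethoxy)-2,2-dimethyl-2H-chromen-8-yl]-6-(3-methylbut-2-en-1-yl)chromane | COc1cc2c(c(OC)c1CC=C(C)C)C[C@H](c1ccc(OCOC)c3c1OC(C)(C)C=C3)CO2 | intermediate
26 | kanzonol I, 8-[(3R)-5,7-dimethoxy-6-(3-methylbut-2-en-1-yl)chroman-3-yl]-2,2-dimethyl-2H-chromen-5-ol | COc1cc2c(c(OC)c1CC=C(C)C)C[C@H](c1ccc(O)c3c1OC(C)(C)C=C3)CO2 | target

Total step count: 11. Longest linear sequence: 9 steps (steps 1, 2 and 5–11 from 1; equally steps 3–11 from 7).

Steps most likely to fail

Step 10. Retro-aldol cleavage of the tertiary aldolate and base-induced loss of water from it may outrun the displacement on an electron-rich fluoroarene that is substituted on both sides of C-2'. The fallback sets out from 19 and returns at 23, and it brings in the oxygen first. Compound 19 is heated with acetohydroxamic acid and K2CO3 in DMSO at 80 °C (SNAr with a hydroxide surrogate) to give the 2'-hydroxy-3'-acetyl isoflavan F1. A Kabbe condensation of F1 with acetone (pyrrolidine, MeOH, 60 °C; enamine aldol condensation, then oxa-Michael closure) gives 23. The MOM ether on O-4' still forces closure onto O-2'.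

Step 7. Facial selectivity may be poor because the aryl group and the bulky benzylic substituent on the alkene differ little in size, and the phenol may slow the catalyst. The fallback sets out from 14 and returns at 16, and it replaces asymmetric catalysis by a resolution. Hydroboration of 14 with 9-BBN (which prefers the 1,1-disubstituted over the trisubstituted alkene) and oxidation with H2O2/NaOH give the racemic phenol alcohol F2. Kinetic resolution follows with Burkholderia cepacia lipase (a triacylglycerol lipase of the hydrolase class) and vinyl acetate in MTBE at 30 °C. The enzyme is taken to acylate the S antipode faster, giving the (S)-acetate F3, which is separated by chromatography. The unreacted R alcohol is 16.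

Step 11. Under acid the tertiary allylic aryl ether of ring D may ionise and close again onto the freed 4'-hydroxyl (migration of the pyran ring). The prenyl alkene may hydrate, or the benzylic cation may alkylate ring A of a second molecule. The fallback sets out from 23 and returns at 26, and it avoids protic acid. KHMDS and PhNTf2 (THF, −78 °C) convert 23 into the enol triflate F4. Palladium-catalysed formate reduction (Pd(OAc)2, PPh3, HCO2H, Et3N, DMF, 60 °C) gives 25, isolated in this variant. A brief treatment with ZnBr2 and n-PrSH in CH2Cl2 at 0 °C removes the MOM group to give 26.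

Further compounds
F1 | step 10 | 1-{3-[(3R)-5,7-dimethoxy-6-(3-methylbut-2-en-1-yl)chroman-3-yl]-2-hydroxy-6-(methoxymethoxy)phenyl}ethan-1-one | COc1cc2c(c(OC)c1CC=C(C)C)C[C@H](c1ccc(OCOC)c(C(C)=O)c1O)CO2
F2 | step 7 | racemic 2-{2-[2-fluoro-4-(methoxymethoxy)phenyl]-3-hydroxypropyl}-3,5-dimethoxy-4-(3-methylbut-2-en-1-yl)phenol | COc1cc(O)c(c(OC)c1CC=C(C)C)CC(c1ccc(OCOC)cc1F)CO
F3 | step 7 | (2S)-2-[2-fluoro-4-(methoxymethoxy)phenyl]-3-[2-hydroxy-4,6-dimethoxy-5-(3-methylbut-2-en-1-yl)phenyl]propyl acetate | COc1cc(O)c(c(OC)c1CC=C(C)C)C[C@@H](c1ccc(OCOC)cc1F)COC(C)=O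
F4 | step 11 | 8-[(3R)-5,7-dimethoxy-6-(3-methylbut-2-en-1-yl)chroman-3-yl]-5-(methoxymethoxy)-2,2-dimethyl-2H-chromen-4-yl trifluoromethanesulfonate | COc1cc2c(c(OC)c1CC=C(C)C)C[C@H](c1ccc(OCOC)c3c1OC(C)(C)C=C3OS(=O)(=O)C(F)(F)F)CO2
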